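**Retrosynthetic overview**

1. Side chain: the (13R)-hydroperoxide and the (E)-C14=C15 bond come from a (13S,14S)-epoxide (Shi epoxidation) by perhydrolysis with inversion and Burgess dehydration; the butenolide ring comes from ring-closing metathesis; the (13E)-alkene and C14–C15 come from Negishi methylalumination of a C13≡C14 alkyne and opening of (R)-2-isopropenyloxirane; 8α-OH and C17 come from a C8 ketone.
2. Ring B: a one-pot formal [3+3] annulation of ring-A lactol 7 (C6 and C10 electrophilic) with β-keto ester 10 (C9 and C7 nucleophilic): O-acylation, Carroll [3,3] shift (C9–C10), decarboxylation, methanolysis, aldol closure (C6–C7).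
3. Enabling feature: the C4 carboxyl carbon C18 is γ to the C6 oxygen, so the ring-A enal acid closes to a five-membered lactol (temporary lactone ring C4–C5–C6–O–C18). Its β-keto ester holds the array C10=C5–C6–O–C(O)=C9 for a [3,3] shift that leaves C6 as an enol lactone (masked aldehyde), and the C4 methyl shields one face. Methanolysis then frees the CO2CH3 group and a 1,5-keto aldehyde whose aldol gives the C6(OH)–C7H2–C8(=O) unit of ring B.
4. Ring order: ring A (steps 1–5), temporary lactone ring (step 6), ring B (step 8), epoxide (step 15), butenolide ring (step 16).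

Key step: step 8

Remark: labdane numbering is used (C18 = ester carbon on C4, C17 = methyl on C8, C20 = methyl on C10, side chain C11–C15, C16 = methyl on C13, butenolide O1′–C5′ with C5′ bonded to C15); the Fráter–Seebach methylation of step 1 is assumed to enter trans to the C2 oxygen, and compounds 1 and 20 are assumed to be commercially available.

**Step 1**
Reactants: 1 ethyl (1R,2S)-2-hydroxycyclohexane-1-carboxylate
Product: 2 ethyl (1R,2S)-2-hydroxy-1-methylcyclohexane-1-carboxylate
Conditions: LiN(i-Pr)2 (2.2 equiv), THF, −50 → −10 °C; then MeI, −50 → 0 °C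
Reagents that add atoms: iodomethane, CI
Why: Fráter–Seebach alkylation: after double deprotonation the methyl group should enter on the face away from the C2 oxygen, which sets the quaternary carbon (the future C4) with methyl trans to the hydroxyl.

**Step 2**
Reactants: 2 ethyl (1R,2S)-2-hydroxy-1-methylcyclohexane-1-carboxylate
Product: 3 ethyl (1R)-1-methyl-2-oxocyclohexane-1-carboxylate
Conditions: Dess–Martin periodinane, NaHCO3, CH2Cl2, rt
Reagents that add atoms: none
Why: Dess–Martin oxidation of the secondary alcohol; the quaternary stereocentre carries no hydrogen and cannot epimerise.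

**Step 3**
Reactants: 3 ethyl (1R)-1-methyl-2-oxocyclohexane-1-carboxylate
Product: 4 ethyl (1R)-1,3-dimethyl-2-oxocyclohexane-1-carboxylate (both C3 epimers)
Conditions: LiN(i-Pr)2, THF, −78 °C; then MeI, −78 → 0 °C
Reagents that add atoms: iodomethane, CI
Why: Kinetic enolate alkylation: the ketone can be deprotonated only on its CH2 side, so the methyl group should enter there; the new centre is left undefined because it becomes sp2 in step 4.

**Step 4**
Reactants: 4 ethyl (1R)-1,3-dimethyl-2-oxocyclohexane-1-carboxylate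
Product: 5 ethyl (1R)-1,3-dimethyl-2-{[(trifluoromethyl)sulfonyl]oxy}cyclohex-2-ene-1-carboxylate
Conditions: KN(SiMe3)2, THF, −78 °C; then PhNTf2, −78 → 0 °C
Reagents that add atoms: N-phenylbis(trifluoromethanesulfonimide), O=S(=O)(N(c1ccccc1)S(=O)(=O)C(F)(F)F)C(F)(F)F
Why: Enolate O-triflation: removal of the only remaining α-hydrogen gives a single regioisomer, trapped as the tetrasubstituted enol triflate.

**Step 5**
Reactants: 5 ethyl (1R)-1,3-dimethyl-2-{[(trifluoromethyl)sulfonyl]oxy}cyclohex-2-ene-1-carboxylate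
Product: 6 ethyl (1R)-2-formyl-1,3-dimethylcyclohex-2-ene-1-carboxylate
Conditions: Pd(OAc)2 (5 mol %), 1,3-bis(diphenylphosphino)propane, CO (1 atm), Et3SiH, Et3N, DMF, 70 °C
Reagents that add atoms: carbon monoxide, [C-]#[O+]
Why: Palladium-catalysed reductive carbonylation (formylation) of an enol triflate should give the tetrasubstituted enal, i.e. the C5=C10 double bond carrying the C6 formyl group and the C10 methyl.

**Step 6**
Reactants: 6 ethyl (1R)-2-formyl-1,3-dimethylcyclohex-2-ene-1-carboxylate
Product: 7 (7aR)-3-hydroxy-4,7a-dimethyl-5,6,7,7a-tetrahydro-2-benzofuran-1(3H)-one (lactol form of the formyl acid, both C3 epimers)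
Conditions: LiOH, THF–H2O, rt; then 1 M HCl to pH 3
Reagents that add atoms: lithium hydroxide, [Li+].[OH-]
Why: Ester saponification, helped by the neighbouring formyl group, followed by ring–chain tautomerism of the γ-formyl acid to the five-membered lactol, which builds the temporary lactone ring C4–C5–C6–O–C18.

**Step 7**
Reactants: 8 tert-butyl 3-oxobutanoate; 9 4-bromobut-1-yne
Product: 10 tert-butyl 2-acetylhex-5-ynoate (racemic)
Conditions: NaH, THF–DMF, 0 °C; then 9, NaI (cat.), 50 °C
Reagents that add atoms: none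
Why: Acetoacetic ester alkylation (SN2 on the primary bromide); the new centre becomes C9 and is set later under equilibrating conditions.

**Step 8**
Reactants: 7 (7aR)-3-hydroxy-4,7a-dimethyl-5,6,7,7a-tetrahydro-2-benzofuran-1(3H)-one; 10 tert-butyl 2-acetylhex-5-ynoate
Product: 15 methyl 6α-hydroxy-8-oxo-15,16,17-trinorlabd-13-yn-18-oate, via pseudo-ester 11 (not isolated), via keto acid 12 (not isolated), via enol lactone ketone 13 (not isolated), via keto aldehyde ester 14 (not isolated)
Conditions: xylenes, 140 °C (t-BuOH and CO2 leave); then cool to 0 °C, MeOH, K2CO3, 0 °C → rt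
Reagents that add atoms: methanol, CO
Why: Proposed new method: the tert-butyl β-keto ester transfers its acyl group thermally to the lactol hydroxyl on the face opposite the C4 methyl (11), whose enol form holds the array C10=C5–C6–O–C(OH)=C9 and undergoes a Carroll [3,3] rearrangement that forms C9–C10 and gives keto acid 12 and, after loss of CO2, enol lactone ketone 13; carbonate in methanol then opens the enol lactone to the methyl ester and the C6 aldehyde (14), and the ketone methyl carbon C7 adds to C6 in an intramolecular aldol reaction. The closest known reactions are the Carroll rearrangement of allylic acetoacetates, the ester-enolate Claisen rearrangements that join two fully substituted carbons (trichodiene syntheses) and the aldol closure of 1,5-keto aldehydes in Robinson annulations; new is that the allylic alcohol component is a lactol, so that the shift leaves C6 at the aldehyde oxidation level. Ring B closes by a 6-(enolendo)-exo-trig aldol addition through a chair. C10 is set in the suprafacial [3,3] shift, the acyloxy group on the lactone face opposite the C4 methyl delivering C9 to that face of C10, while C9 (α to the C8 ketone), C5 (α to the aldehyde until the reversible aldol locks it) and C6 should settle under thermodynamic control as the trans-fused ketol with equatorial C9 side chain and equatorial 6α-hydroxyl, because an axial 6-hydroxyl would be 1,3-diaxial to both the C4 and the C10 methyl. The step needs the [3,3] shift at C10 to win over ion-pair return at C6 and over 1,3-acyloxy migration, which the non-acidic thermal conditions and the weak acylal C6–O bond should favour, and it needs aldol addition without E1cB loss of the new hydroxyl, which mild carbonate at low temperature should secure.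

**Step 9**
Reactants: 15 methyl 6α-hydroxy-8-oxo-15,16,17-trinorlabd-13-yn-18-oate
Product: 16 methyl 6α-hydroxy-15,16-dinorlabd-8(17)-en-13-yn-18-oate
Conditions: Zn, CH2Br2, TiCl4, THF (reagent pre-formed at 0 °C); then 15, CH2Cl2, 0 °C → rt
Reagents that add atoms: dibromomethane, BrCBr
Why: Lombardo methylenation: the non-basic titanium methylene reagent should convert the hindered, enolisable ketone into the exocyclic alkene without retro-aldol reaction, dehydration or attack on the ester.

**Step 10**
Reactants: 16 methyl 6α-hydroxy-15,16-dinorlabd-8(17)-en-13-yn-18-oate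
Product: 18 methyl 6α,8α-dihydroxy-15,16-dinorlabd-13-yn-18-oate, via organomercurial 17 (not isolated)
Conditions: Hg(OAc)2 (1.1 equiv), THF–H2O, rt; then NaOH (aq), NaBH4, 0 °C
Reagents that add atoms: water, O
Why: Oxymercuration–demercuration (Markovnikov hydration): water should attack C8 from the equatorial α-face, away from the axial C10 methyl, as in the hydration of labd-8(17)-enes to 8α-ols, which sets C8; the 1,1-disubstituted alkene reacts much faster than the terminal alkyne.

**Step 11**
Reactants: 18 methyl 6α,8α-dihydroxy-15,16-dinorlabd-13-yn-18-oate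
Product: 19 methyl 6α,8α-bis(triethylsilyloxy)-15,16-dinorlabd-13-yn-18-oate
Conditions: Et3SiOTf (3 equiv), 2,6-lutidine, CH2Cl2, −78 → 0 °C
Reagents that add atoms: triethylsilyl trifluoromethanesulfonate, CC[Si](CC)(CC)OS(=O)(=O)C(F)(F)F
Why: Silyl ether formation with the silyl triflate covers the hindered secondary 6α-OH and the tertiary 8α-OH, so that later acylation and dehydration can touch only side-chain hydroxyls.

**Step 12**
Reactants: 20 rac-2-(prop-1-en-2-yl)oxirane
Product: 21 (R)-2-(prop-1-en-2-yl)oxirane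
Conditions: (salen)Co(OAc) [salen = N,N′-bis(3,5-di-tert-butylsalicylidene)cyclohexane-1,2-diaminate; the enantiomer of the complex that hydrolyses the (S)-epoxide faster] (0.5 mol %), H2O (0.55 equiv), 0 °C → rt; distillation
Reagents that add atoms: none
Why: Jacobsen hydrolytic kinetic resolution: the chiral cobalt–salen complex hydrates one enantiomer of the terminal epoxide much faster and should leave the (R)-epoxide, which carries the future C5′ stereocentre.

**Step 13**
Reactants: 19 methyl 6α,8α-bis(triethylsilyloxy)-15,16-dinorlabd-13-yn-18-oate; 21 (R)-2-(prop-1-en-2-yl)oxirane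
Product: 23 methyl (13E)-15-[(1S)-1-hydroxy-2-methylprop-2-en-1-yl]-6α,8α-bis(triethylsilyloxy)labd-13-en-18-oate, via alkenylalane 22 (not isolated)
Conditions: Cp2ZrCl2 (0.5 equiv), AlMe3 (3 equiv), ClCH2CH2Cl, 0 °C → rt; evaporate; hexane, n-BuLi (1 equiv), −78 °C; then 21, THF, −78 → 0 °C
Reagents that add atoms: trimethylaluminium, C[Al](C)C
Why: Negishi zirconium-catalysed methylalumination (syn addition, methyl to the internal carbon) should give the (E)-alkenylalane 22, which after activation by n-BuLi opens the epoxide at its CH2 terminus, so that the (13E)-alkene is set by the carbometalation and C5′ (S) comes unchanged from 21.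

**Step 14**
Reactants: 23 methyl (13E)-15-[(1S)-1-hydroxy-2-methylprop-2-en-1-yl]-6α,8α-bis(triethylsilyloxy)labd-13-en-18-oate
Product: 24 acrylate of 23 at the C5′ oxygen
Conditions: acryloyl chloride, i-Pr2NEt, DMAP (cat.), CH2Cl2, −20 → 0 °C
Reagents that add atoms: acryloyl chloride, C=CC(=O)Cl
Why: O-Acylation of the only free hydroxyl.

**Step 15**
Reactants: 24 acrylate of 23
Product: 25 (13S,14S)-13,14-epoxide of 24
Conditions: L-fructose-derived enantiomer of the Shi ketone (1 equiv), Oxone (2KHSO5·KHSO4·K2SO4), NaHCO3 (pH 8), MeCN–(MeO)2CH2–H2O, 0 °C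
Reagents that add atoms: potassium peroxymonosulfate (active part of Oxone), [K+].[O-]S(=O)(=O)OO
Why: Shi asymmetric epoxidation (chiral dioxirane, reagent control): this ketone enantiomer should deliver oxygen to the face of the electron-rich (E)-trisubstituted alkene that gives the (13S,14S)-epoxide, while the acrylate and the acyloxy-deactivated isopropenyl group react far more slowly.

**Step 16**
Reactants: 25 (13S,14S)-13,14-epoxide of 24
Product: 26 methyl (13S,14S)-13,14-epoxy-15-[(2S)-3-methyl-5-oxo-2,5-dihydrofuran-2-yl]-6α,8α-bis(triethylsilyloxy)labdan-18-oate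
Conditions: second-generation Grubbs catalyst (H2IMes)(PCy3)Cl2Ru=CHPh (10 mol %), CH2Cl2, 40 °C
Reagents that add atoms: none
Why: Ring-closing metathesis of the acrylate on the 1,1-disubstituted alkene closes the 4-methylbutenolide and releases ethene; C13=C14 is already masked as the epoxide, so no other alkene can compete, and C5′ is not touched.

**Step 17**
Reactants: 26 epoxy butenolide
Product: 27 methyl (13R,14S)-13-hydroperoxy-14-hydroxy-15-[(2S)-3-methyl-5-oxo-2,5-dihydrofuran-2-yl]-6α,8α-bis(triethylsilyloxy)labdan-18-oate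
Conditions: anhydrous H2O2 in Et2O (excess), MoO2(acac)2 (10 mol %), 0 °C → rt
Reagents that add atoms: hydrogen peroxide, OO
Why: Molybdenum-catalysed perhydrolysis of an epoxide: H2O2 should open the ring at the more substituted carbon C13 with inversion (SN2-like), which gives the (13R)-hydroperoxide and leaves C14 with its oxygen.

**Step 18**
Reactants: 27 hydroxy hydroperoxide
Product: 28 the 13-(triethylsilylperoxy) derivative of 27
Conditions: Et3SiCl (1.05 equiv), imidazole, DMF, −40 °C
Reagents that add atoms: chlorotriethylsilane, CC[Si](Cl)(CC)CC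
Why: Selective O-silylation: the hydroperoxide, more acidic and more nucleophilic than the hindered secondary alcohol beside a quaternary carbon, should be silylated first.

**Step 19**
Reactants: 28 silyl peroxide alcohol
Product: 29 methyl (13R,14E)-15-[(2S)-3-methyl-5-oxo-2,5-dihydrofuran-2-yl]-6α,8α-bis(triethylsilyloxy)-13-(triethylsilylperoxy)labd-14-en-18-oate
Conditions: Burgess reagent (methyl N-(triethylammoniosulfonyl)carbamate), benzene, 50 °C
Reagents that add atoms: none
Why: Burgess dehydration (syn elimination): C13 carries no hydrogen, so only a C15 hydrogen can be lost, which should give the (E)-C14=C15 alkene without touching the C13 or C5′ stereocentres.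

**Step 20**
Reactants: 29 tris-silylated precursor
Product: 30 methyl (13R,14E)-13-hydroperoxy-6α,8α-dihydroxy-15-[(2S)-3-methyl-5-oxo-2,5-dihydrofuran-2-yl]labd-14-en-18-oate (CNP0128148.1)
Conditions: HF·pyridine, pyridine, THF, 0 °C → rt
Reagents that add atoms: none
Why: Fluoride-mediated cleavage of the two silyl ethers and the silyl peroxide under buffered, non-basic conditions, under which the butenolide and the tertiary allylic hydroperoxide should survive.

**Compound list**

1 | ethyl (1R,2S)-2-hydroxycyclohexane-1-carboxylate | CCOC(=O)[C@@H]1CCCC[C@@H]1O | starting material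
2 | ethyl (1R,2S)-2-hydroxy-1-methylcyclohexane-1-carboxylate | CCOC(=O)[C@]1(C)CCCC[C@@H]1O | intermediate
3 | ethyl (1R)-1-methyl-2-oxocyclohexane-1-carboxylate | CCOC(=O)[C@]1(C)CCCCC1=O | intermediate
4 | ethyl (1R)-1,3-dimethyl-2-oxocyclohexane-1-carboxylate (C3 epimers) | CCOC(=O)[C@]1(C)CCCC(C)C1=O | intermediate
5 | ethyl (1R)-1,3-dimethyl-2-{[(trifluoromethyl)sulfonyl]oxy}cyclohex-2-ene-1-carboxylate | CCOC(=O)[C@]1(C)CCCC(C)=C1OS(=O)(=O)C(F)(F)F | intermediate
6 | ethyl (1R)-2-formyl-1,3-dimethylcyclohex-2-ene-1-carboxylate | CCOC(=O)[C@]1(C)CCCC(C)=C1C=O | intermediate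
7 | (7aR)-3-hydroxy-4,7a-dimethyl-5,6,7,7a-tetrahydro-2-benzofuran-1(3H)-one (C3 epimers) | O=C1OC(O)C2=C(C)CCC[C@@]12C | intermediate
8 | tert-butyl 3-oxobutanoate | CC(=O)CC(=O)OC(C)(C)C | starting material
9 | 4-bromobut-1-yne | BrCCC#C | starting material
10 | tert-butyl 2-acetylhex-5-ynoate (racemic) | CC(=O)C(CCC#C)C(=O)OC(C)(C)C | intermediate
11 | (3R,7aR)-4,7a-dimethyl-1-oxo-1,3,5,6,7,7a-hexahydro-2-benzofuran-3-yl 2-acetylhex-5-ynoate (acyloxy trans to the 7a-methyl) | O=C1O[C@@H](OC(=O)C(CCC#C)C(C)=O)C2=C(C)CCC[C@@]12C | intermediate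
12 | 2-acetyl-2-[(4S,7aR)-4,7a-dimethyl-1-oxo-1,4,5,6,7,7a-hexahydro-2-benzofuran-4-yl]hex-5-ynoic acid (C2 epimers) | O=C1OC=C2[C@@]1(C)CCC[C@]2(C)C(CCC#C)(C(C)=O)C(=O)O | intermediate
13 | (4R,7aR)-4,7a-dimethyl-4-(2-oxohept-6-yn-3-yl)-5,6,7,7a-tetrahydro-2-benzofuran-1(4H)-one (side-chain epimers) | O=C1OC=C2[C@@]1(C)CCC[C@]2(C)C(CCC#C)C(C)=O | intermediate
14 | methyl (1R,3S)-2-formyl-1,3-dimethyl-3-(2-oxohept-6-yn-3-yl)cyclohexane-1-carboxylate (epimers at C2 and the side-chain CH) | COC(=O)[C@]1(C)CCC[C@](C)(C(CCC#C)C(C)=O)C1C=O | intermediate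
15 | methyl 6α-hydroxy-8-oxo-15,16,17-trinorlabd-13-yn-18-oate | COC(=O)[C@]1(C)CCC[C@@]2(C)[C@H]1[C@@H](O)CC(=O)[C@@H]2CCC#C | intermediate
16 | methyl 6α-hydroxy-15,16-dinorlabd-8(17)-en-13-yn-18-oate | COC(=O)[C@]1(C)CCC[C@@]2(C)[C@H]1[C@@H](O)CC(=C)[C@@H]2CCC#C | intermediate
17 | methyl 17-(acetoxymercurio)-6α,8α-dihydroxy-15,16-dinorlabd-13-yn-18-oate | COC(=O)[C@]1(C)CCC[C@@]2(C)[C@H]1[C@@H](O)C[C@@](C[Hg]OC(C)=O)(O)[C@@H]2CCC#C | intermediate
18 | methyl 6α,8α-dihydroxy-15,16-dinorlabd-13-yn-18-oate | COC(=O)[C@]1(C)CCC[C@@]2(C)[C@H]1[C@@H](O)C[C@@](C)(O)[C@@H]2CCC#C | intermediate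
19 | methyl 6α,8α-bis(triethylsilyloxy)-15,16-dinorlabd-13-yn-18-oate | COC(=O)[C@]1(C)CCC[C@@]2(C)[C@H]1[C@@H](O[Si](CC)(CC)CC)C[C@@](C)(O[Si](CC)(CC)CC)[C@@H]2CCC#C | intermediate
20 | rac-2-(prop-1-en-2-yl)oxirane | CC(=C)C1CO1 | starting material
21 | (R)-2-(prop-1-en-2-yl)oxirane | CC(=C)[C@@H]1CO1 | intermediate
22 | methyl (13E)-14-(dimethylalumanyl)-6α,8α-bis(triethylsilyloxy)-15-norlabd-13-en-18-oate | COC(=O)[C@]1(C)CCC[C@@]2(C)[C@H]1[C@@H](O[Si](CC)(CC)CC)C[C@@](C)(O[Si](CC)(CC)CC)[C@@H]2CC/C(C)=C/[Al](C)C | intermediate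
23 | methyl (13E)-15-[(1S)-1-hydroxy-2-methylprop-2-en-1-yl]-6α,8α-bis(triethylsilyloxy)labd-13-en-18-oate | COC(=O)[C@]1(C)CCC[C@@]2(C)[C@H]1[C@@H](O[Si](CC)(CC)CC)C[C@@](C)(O[Si](CC)(CC)CC)[C@@H]2CC/C(C)=C/C[C@H](O)C(C)=C | intermediate
24 | acrylate of 23 | COC(=O)[C@]1(C)CCC[C@@]2(C)[C@H]1[C@@H](O[Si](CC)(CC)CC)C[C@@](C)(O[Si](CC)(CC)CC)[C@@H]2CC/C(C)=C/C[C@H](OC(=O)C=C)C(C)=C | intermediate
25 | (13S,14S)-13,14-epoxide of 24 | COC(=O)[C@]1(C)CCC[C@@]2(C)[C@H]1[C@@H](O[Si](CC)(CC)CC)C[C@@](C)(O[Si](CC)(CC)CC)[C@@H]2CC[C@]1(C)O[C@H]1C[C@H](OC(=O)C=C)C(C)=C | intermediate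
26 | methyl (13S,14S)-13,14-epoxy-15-[(2S)-3-methyl-5-oxo-2,5-dihydrofuran-2-yl]-6α,8α-bis(triethylsilyloxy)labdan-18-oate | COC(=O)[C@]1(C)CCC[C@@]2(C)[C@H]1[C@@H](O[Si](CC)(CC)CC)C[C@@](C)(O[Si](CC)(CC)CC)[C@@H]2CC[C@]1(C)O[C@H]1C[C@@H]1OC(=O)C=C1C | intermediate
27 | methyl (13R,14S)-13-hydroperoxy-14-hydroxy-15-[(2S)-3-methyl-5-oxo-2,5-dihydrofuran-2-yl]-6α,8α-bis(triethylsilyloxy)labdan-18-oate | COC(=O)[C@]1(C)CCC[C@@]2(C)[C@H]1[C@@H](O[Si](CC)(CC)CC)C[C@@](C)(O[Si](CC)(CC)CC)[C@@H]2CC[C@@](C)(OO)[C@@H](O)C[C@@H]1OC(=O)C=C1C | intermediate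
28 | 13-(triethylsilylperoxy) derivative of 27 | COC(=O)[C@]1(C)CCC[C@@]2(C)[C@H]1[C@@H](O[Si](CC)(CC)CC)C[C@@](C)(O[Si](CC)(CC)CC)[C@@H]2CC[C@@](C)(OO[Si](CC)(CC)CC)[C@@H](O)C[C@@H]1OC(=O)C=C1C | intermediate
29 | methyl (13R,14E)-15-[(2S)-3-methyl-5-oxo-2,5-dihydrofuran-2-yl]-6α,8α-bis(triethylsilyloxy)-13-(triethylsilylperoxy)labd-14-en-18-oate | COC(=O)[C@]1(C)CCC[C@@]2(C)[C@H]1[C@@H](O[Si](CC)(CC)CC)C[C@@](C)(O[Si](CC)(CC)CC)[C@@H]2CC[C@](C)(/C=C/[C@@H]1OC(=O)C=C1C)OO[Si](CC)(CC)CC | intermediate
30 | methyl (13R,14E)-13-hydroperoxy-6α,8α-dihydroxy-15-[(2S)-3-methyl-5-oxo-2,5-dihydrofuran-2-yl]labd-14-en-18-oate | COC(=O)[C@]1(C)CCC[C@@]2(C)[C@H]1[C@@H](O)C[C@@](C)(O)[C@@H]2CC[C@](C)(/C=C/[C@@H]1OC(=O)C=C1C)OO | target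

**Totals**

Total step count: 20. Longest linear sequence: 18 steps (steps 1–6, 8–11, 13–20).

**Steps most likely to fail**

Step 8 (proposed new method). The pseudo-ester may ionise at the acylal C6–O bond, so that C9 is alkylated at C6 (ion-pair return) or the acyloxy group migrates to C10. The crowded [3,3] transition state, with both termini fully substituted, may also be too slow; in the basic stage the ketol may lose water by E1cB or close to the cis-fused ring. Fallback (known chemistry), from 7 back to 15: lactol 7 is acetylated (Ac2O, pyridine, DMAP) to the trans acetate F1. Commercial 5-(trimethylsilyl)pent-4-yn-1-ol is oxidised (Dess–Martin periodinane) to 5-(trimethylsilyl)pent-4-ynal F2, which (PhO)3P/Br2 converts into the gem-dibromide F3. Takai–Utimoto alkylidenation of F1 with F3 (TiCl4, TMEDA, Zn, PbCl2 cat., THF) gives the (Z)-vinyl ether F4. Its thermal Claisen rearrangement (toluene, 110 °C; C9 is now only tertiary in the transition state) gives the enol lactone ketone F5. K2CO3 in MeOH then removes the alkynyl silyl group, opens the enol lactone and closes ring B to 15.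

Step 17. H2O2 may attack C14 instead of C13, C13 may ionise with loss of configuration, or the Lewis-acidic catalyst may rearrange the epoxide to a carbonyl compound. Fallback, from 24 back to 30: ring-closing metathesis of 24 (second-generation Grubbs catalyst; closure on the isopropenyl group must here outrun closure on the trisubstituted C13=C14 alkene) gives the (13E)-butenolide F6. A Schenck ene reaction (O2, tetraphenylporphyrin, visible light, CH2Cl2, 0 °C) gives the (13R)-hydroperoxide F7 after chromatographic separation of isomers, since this alkene offers little facial or regiochemical bias. HF·pyridine then gives 30.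

Step 13. The activated alkenylalane may open the vinyl epoxide at the isopropenyl terminus (SN2′), or n-BuLi may add to the methyl ester. Fallback, from 19 back to 23: the methylalumination mixture is quenched with I2 to give the (E)-vinyl iodide F8, which is joined to 21 by iodine–lithium exchange (t-BuLi, Et2O, −100 °C) and BF3·OEt2-assisted epoxide opening, returning to 23.

**Further compounds**

F1 | step 8 | (3R,7aR)-4,7a-dimethyl-1-oxo-1,3,5,6,7,7a-hexahydro-2-benzofuran-3-yl acetate | O=C1O[C@@H](OC(C)=O)C2=C(C)CCC[C@@]12C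
F2 | step 8 | 5-(trimethylsilyl)pent-4-ynal | O=CCCC#C[Si](C)(C)C
F3 | step 8 | (5,5-dibromopent-1-yn-1-yl)trimethylsilane | BrC(Br)CCC#C[Si](C)(C)C
F4 | step 8 | (3R,7aR)-4,7a-dimethyl-3-{[(2Z)-7-(trimethylsilyl)hept-2-en-6-yn-2-yl]oxy}-5,6,7,7a-tetrahydro-2-benzofuran-1(3H)-one | O=C1O[C@@H](O/C(C)=C\CCC#C[Si](C)(C)C)C2=C(C)CCC[C@@]12C
F5 | step 8 | (4R,7aR)-4,7a-dimethyl-4-[2-oxo-7-(trimethylsilyl)hept-6-yn-3-yl]-5,6,7,7a-tetrahydro-2-benzofuran-1(4H)-one | O=C1OC=C2[C@@]1(C)CCC[C@]2(C)C(CCC#C[Si](C)(C)C)C(C)=O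
F6 | step 17 | methyl (13E)-15-[(2S)-3-methyl-5-oxo-2,5-dihydrofuran-2-yl]-6α,8α-bis(triethylsilyloxy)labd-13-en-18-oate | COC(=O)[C@]1(C)CCC[C@@]2(C)[C@H]1[C@@H](O[Si](CC)(CC)CC)C[C@@](C)(O[Si](CC)(CC)CC)[C@@H]2CC/C(C)=C/C[C@@H]1OC(=O)C=C1C
F7 | step 17 | methyl (13R,14E)-13-hydroperoxy-15-[(2S)-3-methyl-5-oxo-2,5-dihydrofuran-2-yl]-6α,8α-bis(triethylsilyloxy)labd-14-en-18-oate | COC(=O)[C@]1(C)CCC[C@@]2(C)[C@H]1[C@@H](O[Si](CC)(CC)CC)C[C@@](C)(O[Si](CC)(CC)CC)[C@@H]2CC[C@](C)(/C=C/[C@@H]1OC(=O)C=C1C)OO
F8 | step 13 | methyl (13E)-14-iodo-6α,8α-bis(triethylsilyloxy)-15-norlabd-13-en-18-oate | COC(=O)[C@]1(C)CCC[C@@]2(C)[C@H]1[C@@H](O[Si](CC)(CC)CC)C[C@@](C)(O[Si](CC)(CC)CC)[C@@H]2CC/C(C)=C/I
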